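The retrosynthesis cuts, in order: the acyl–oxygen bond of the primary veratrate; C4–C5 of the oxolane, after C4 is raised to a ketone and C5 is given a disposable CO2Bn group; the O1–C5 ether bond; and C2–C3.
Enabling feature: in the single oxolane ring, C5 is a bare CH2 flanked by O1 and the oxygenated C4. It can therefore enter as the α-carbon of a glycolate hung on the C2 oxygen and be acylated by a carboxyl derivative at C4.
Forward order: C2–C3 (boron aldol of a 3-silyloxypropanoyl oxazolidinone with veratraldehyde), O1–C5 (carbenoid O–H insertion), C4–C5 (Dieckmann-type closure of the ring with the auxiliary as leaving group). Loss of CO2, ketone reduction, desilylation and esterification follow.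
Stereochemistry: (S)-4-benzyloxazolidin-2-one fixes C2 (S) and C3 (R) as a syn pair that becomes cis on the ring. C4 (S) follows from hydride attack on the ketone face opposite both substituents, which gives the all-cis triad.

Key step: step 4

Assumption: 3-[(tert-butyldimethylsilyl)oxy]propanoic acid is taken as a catalogue compound; ring atoms carry the target numbering (O1, C2 aryl, C3 CH2O, C4 OH, C5 H2) in all explanations, and the C3 descriptor changes from S to R on reduction of the C4 ketone only because C4 then ranks below C2.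

Step 1
Reactants: 1 3-[(tert-butyldimethylsilyl)oxy]propanoic acid; 2 (S)-4-benzyl-1,3-oxazolidin-2-one
Product: 4 (S)-4-benzyl-3-{3-[(tert-butyldimethylsilyl)oxy]propanoyl}-1,3-oxazolidin-2-one, via mixed pivalic anhydride 3 (not isolated)
Conditions: t-BuCOCl, Et3N, THF, −20 °C; then LiCl, 2, −20 °C → rt
Reagents that add atoms: pivaloyl chloride, CC(C)(C)C(=O)Cl (its acyl group is carried by 3 only)
Why: Mixed-anhydride N-acylation of an oxazolidinone (LiCl/Et3N variant) needs no strong base, so the β-silyloxy chain should not eliminate, the nucleophile attacks the less hindered carbonyl of 3, and no stereocentre is formed.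

Step 2
Reactants: 4 (S)-4-benzyl-3-{3-[(tert-butyldimethylsilyl)oxy]propanoyl}-1,3-oxazolidin-2-one; 5 veratraldehyde (3,4-dimethoxybenzaldehyde)
Product: 8 (S)-4-benzyl-3-[(2S,3S)-2-{[(tert-butyldimethylsilyl)oxy]methyl}-3-(3,4-dimethoxyphenyl)-3-hydroxypropanoyl]-1,3-oxazolidin-2-one (syn aldol), via Z-dibutylboron enolate 6 (not isolated), via dibutylboron aldolate 7 (not isolated)
Conditions: Bu2BOTf, Et3N, CH2Cl2, −78 → 0 °C; 5, −78 → 0 °C; pH 7 buffer, MeOH, 30% H2O2, 0 °C
Reagents that add atoms: dibutylboron triflate, CCCCB(CCCC)OS(=O)(=O)C(F)(F)F (its Bu2B group is carried by 6 and 7 only)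
Why: Evans syn aldol, in which soft enolisation gives the Z-boron enolate 6 and this adds to 5 through a chair Zimmerman–Traxler transition state on the enolate face away from the benzyl group of the auxiliary, setting the (2S,3S) syn pair that becomes ring C3 and C2, while the weakly Lewis basic silyl ether oxygen disfavours β-elimination.

Step 3
Reactants: 8 syn aldol adduct; 9 benzyl diazoacetate
Product: 10 benzyl 2-{(1S,2S)-3-[(S)-4-benzyl-2-oxo-1,3-oxazolidin-3-yl]-2-{[(tert-butyldimethylsilyl)oxy]methyl}-1-(3,4-dimethoxyphenyl)-3-oxopropoxy}acetate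
Conditions: Rh2(OAc)4 (1 mol %), CH2Cl2, rt, slow addition of 9
Reagents that add atoms: none
Why: Dirhodium-carbenoid O–H insertion forms the O1–C5 ether bond under neutral conditions, which avoids the retro-aldol and elimination pathways of a base-mediated Williamson alkylation and leaves C2 untouched because its C–O bond is not broken.

Step 4
Reactants: 10 glycolate ether of the aldol imide
Product: 12 benzyl (4S,5S)-4-{[(tert-butyldimethylsilyl)oxy]methyl}-5-(3,4-dimethoxyphenyl)-3-oxooxolane-2-carboxylate (aryl and silyloxymethyl cis; carboxyl-bearing carbon as an epimer mixture), via lithium glycolate enolate 11 (not isolated)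
Conditions: LiN(SiMe3)2 (2.2 equiv), THF (dilute), −78 °C; AcOH, −78 °C
Reagents that add atoms: LiN(SiMe3)2, [Li]N([Si](C)(C)C)[Si](C)(C)C (its lithium is carried by 11 only)
Why: The amide base removes a proton from the unhindered OCH2CO2Bn group, the enolate carbon (future C5) adds to the exocyclic imide carbonyl (future C4), and collapse of the tetrahedral adduct expels the lithium oxazolidinide, so the C4–C5 bond and the oxolane form in one operation. The closest known reaction type is the Dieckmann condensation of O-alkylated glycolates to 3-oxooxolane-2-carboxylates, joined to the known Claisen-like cyclisation of Evans aldol adducts that bear an enolisable ester on the carbinol oxygen and lose the auxiliary as leaving group. The ring closes in the 5-(enolexo)-exo-trig mode, whereas attack on the ring carbonyl of the auxiliary would require a seven-membered transition state. The only new stereocentre, C5, is deliberately uncontrolled because it lies between two carbonyl groups, equilibrates through the enol and is erased in step 5, while C2 and C3 are carried through unchanged. The step needs deprotonation at the glycolate CH2 and not at C3–H, whose enolate would expel the C2 oxygen or the silyloxy group or close onto the glycolate carbonyl; A(1,3) strain between the auxiliary and the branched C3 keeps that C–H out of alignment with the imide carbonyl, and the second equivalent of base holds the product as its C4–C5 enolate so that C3 cannot epimerise. The oxazolidinide released is not nucleophilic, so the benzyl ester is not scrambled as it could be by an alkoxide leaving group, and −78 °C suppresses a [1,2]-Wittig shift of the benzylic ether.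

Step 5
Reactants: 12 β-keto benzyl ester
Product: 14 (4S,5S)-4-{[(tert-butyldimethylsilyl)oxy]methyl}-5-(3,4-dimethoxyphenyl)oxolan-3-one (4,5-cis), via β-keto acid 13 (not isolated)
Conditions: H2 (1 atm), 10% Pd/C, EtOAc, rt, short contact; filter, 40 °C; crude 14 used at once
Reagents that add atoms: none
Why: Benzyl ester hydrogenolysis followed by β-keto acid decarboxylation is neutral throughout, CO2 leaves through the cyclic transition state to the C4–C5 enol that is protonated at C5 so C3 is never deprotonated, the silyl ether is inert, and the brief exposure should spare the benzylic C2–O1 bond.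

Step 6
Reactants: 14 cis-oxolan-3-one
Product: 15 (3S,4R,5S)-4-{[(tert-butyldimethylsilyl)oxy]methyl}-5-(3,4-dimethoxyphenyl)oxolan-3-ol (all-cis)
Conditions: LiBH(s-Bu)3, THF, −78 °C; NaOH, H2O2, 0 °C
Reagents that add atoms: none
Why: Diastereoselective ketone reduction with a bulky trialkylborohydride, in which hydride reaches C4 from the ring face opposite the cis C2 aryl and C3 silyloxymethyl groups and so places the new hydroxyl on their face (4S in target numbering), while at −78 °C addition should outrun enolisation.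

Step 7
Reactants: 15 all-cis silyl ether alcohol
Product: 16 (3S,4R,5S)-5-(3,4-dimethoxyphenyl)-4-(hydroxymethyl)oxolan-3-ol
Conditions: Bu4NF, THF, 0 °C → rt
Reagents that add atoms: none
Why: Fluoride-mediated desilylation, driven by Si–F bond formation, touches no other group, and any silyl migration to the C4 oxygen during step 6 converges on the same diol.

Step 8
Reactants: 16 all-cis diol; 17 3,4-dimethoxybenzoyl chloride
Product: 18 [(2S,3R,4S)-2-(3,4-dimethoxyphenyl)-4-hydroxyoxolan-3-yl]methyl 3,4-dimethoxybenzoate (CNP0317486.2)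
Conditions: 2,4,6-collidine, CH2Cl2, −78 → −20 °C
Reagents that add atoms: none
Why: Chemoselective acylation of a primary over a secondary alcohol with an acyl chloride and a hindered pyridine base at low temperature should esterify only the CH2OH group, because the C4 hydroxyl is secondary and buried on the crowded all-cis face, and no stereocentre is affected.

Compound list
1 | 3-[(tert-butyldimethylsilyl)oxy]propanoic acid | CC(C)(C)[Si](C)(C)OCCC(=O)O | starting material
2 | (S)-4-benzyl-1,3-oxazolidin-2-one | O=C1N[C@@H](Cc2ccccc2)CO1 | starting material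
3 | 3-[(tert-butyldimethylsilyl)oxy]propanoic pivalic anhydride | CC(C)(C)[Si](C)(C)OCCC(=O)OC(=O)C(C)(C)C | intermediate
4 | (S)-4-benzyl-3-{3-[(tert-butyldimethylsilyl)oxy]propanoyl}-1,3-oxazolidin-2-one | CC(C)(C)[Si](C)(C)OCCC(=O)N1C(=O)OC[C@@H]1Cc1ccccc1 | intermediate
5 | veratraldehyde | COc1ccc(C=O)cc1OC | starting material
6 | (S)-4-benzyl-3-[(Z)-1-(dibutylboryloxy)-3-(tert-butyldimethylsilyloxy)prop-1-enyl]-1,3-oxazolidin-2-one | CCCCB(CCCC)O/C(=C\CO[Si](C)(C)C(C)(C)C)N1C(=O)OC[C@@H]1Cc1ccccc1 | intermediate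
7 | O-dibutylboryl derivative of 8 (boron aldolate, 2S,3S) | O=C([C@@H](CO[Si](C)(C)C(C)(C)C)[C@H](OB(CCCC)CCCC)c1ccc(OC)c(OC)c1)N1C(=O)OC[C@@H]1Cc1ccccc1 | intermediate
8 | (S)-4-benzyl-3-[(2S,3S)-2-{[(tert-butyldimethylsilyl)oxy]methyl}-3-(3,4-dimethoxyphenyl)-3-hydroxypropanoyl]-1,3-oxazolidin-2-one | O=C([C@@H](CO[Si](C)(C)C(C)(C)C)[C@H](O)c1ccc(OC)c(OC)c1)N1C(=O)OC[C@@H]1Cc1ccccc1 | intermediate
9 | benzyl diazoacetate | [N-]=[N+]=CC(=O)OCc1ccccc1 | starting material
10 | benzyl 2-{(1S,2S)-3-[(S)-4-benzyl-2-oxo-1,3-oxazolidin-3-yl]-2-{[(tert-butyldimethylsilyl)oxy]methyl}-1-(3,4-dimethoxyphenyl)-3-oxopropoxy}acetate | O=C([C@@H](CO[Si](C)(C)C(C)(C)C)[C@H](OCC(=O)OCc1ccccc1)c1ccc(OC)c(OC)c1)N1C(=O)OC[C@@H]1Cc1ccccc1 | intermediate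
11 | lithium ester enolate of 10, deprotonated at the OCH2CO2Bn carbon (enolate geometry not defined) | O=C([C@@H](CO[Si](C)(C)C(C)(C)C)[C@H](OC=C(O[Li])OCc1ccccc1)c1ccc(OC)c(OC)c1)N1C(=O)OC[C@@H]1Cc1ccccc1 | intermediate
12 | benzyl (4S,5S)-4-{[(tert-butyldimethylsilyl)oxy]methyl}-5-(3,4-dimethoxyphenyl)-3-oxooxolane-2-carboxylate | O=C(OCc1ccccc1)C1O[C@H](c2ccc(OC)c(OC)c2)[C@H](CO[Si](C)(C)C(C)(C)C)C1=O | intermediate
13 | (4S,5S)-4-{[(tert-butyldimethylsilyl)oxy]methyl}-5-(3,4-dimethoxyphenyl)-3-oxooxolane-2-carboxylic acid | O=C(O)C1O[C@H](c2ccc(OC)c(OC)c2)[C@H](CO[Si](C)(C)C(C)(C)C)C1=O | intermediate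
14 | (4S,5S)-4-{[(tert-butyldimethylsilyl)oxy]methyl}-5-(3,4-dimethoxyphenyl)oxolan-3-one | C1O[C@H](c2ccc(OC)c(OC)c2)[C@H](CO[Si](C)(C)C(C)(C)C)C1=O | intermediate
15 | (3S,4R,5S)-4-{[(tert-butyldimethylsilyl)oxy]methyl}-5-(3,4-dimethoxyphenyl)oxolan-3-ol | CC(C)(C)[Si](C)(C)OC[C@@H]1[C@H](O)CO[C@@H]1c1ccc(OC)c(OC)c1 | intermediate
16 | (3S,4R,5S)-5-(3,4-dimethoxyphenyl)-4-(hydroxymethyl)oxolan-3-ol | OC[C@@H]1[C@H](O)CO[C@@H]1c1ccc(OC)c(OC)c1 | intermediate
17 | 3,4-dimethoxybenzoyl chloride | COc1ccc(C(=O)Cl)cc1OC | starting material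
18 | [(2S,3R,4S)-2-(3,4-dimethoxyphenyl)-4-hydroxyoxolan-3-yl]methyl 3,4-dimethoxybenzoate | COc1ccc(C(=O)OC[C@@H]2[C@H](O)CO[C@@H]2c2ccc(OC)c(OC)c2)cc1OC | target

Total step count: 8. Longest linear sequence: 8 (1 or 2 to 18).

Steps most likely to fail

**Step 4.**
- Risk: deprotonation at C3–H could compete with the glycolate CH2 and lead to β-elimination of the C2 oxygen or of the silyloxy group. Addition to the crowded imide carbonyl could also be sluggish.
- Fallback: the same ring is closed at O1–C5 under neutral conditions.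
- Setting out from 8, transamination with MeONHMe·HCl and AlMe3 (CH2Cl2, −20 → 0 °C) should give the Weinreb amide (2S,3S)-2-{[(tert-butyldimethylsilyl)oxy]methyl}-3-(3,4-dimethoxyphenyl)-3-hydroxy-N-methoxy-N-methylpropanamide F1.
- Excess lithium enolate of benzyl acetate (LiN(i-Pr)2, THF, −78 °C) should convert it into benzyl (4S,5S)-4-{[(tert-butyldimethylsilyl)oxy]methyl}-5-(3,4-dimethoxyphenyl)-5-hydroxy-3-oxopentanoate F2.
- Regitz diazo transfer (4-acetamidobenzenesulfonyl azide, Et3N, MeCN) should give benzyl (4S,5S)-4-{[(tert-butyldimethylsilyl)oxy]methyl}-2-diazo-5-(3,4-dimethoxyphenyl)-5-hydroxy-3-oxopentanoate F3.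
- Intramolecular O–H insertion catalysed by Rh2(OAc)4 (CH2Cl2, rt) comes back to the route at 12. Steps 3 and 4 are bypassed.

**Step 5.**
- Risk: once the free ketone is exposed, C3 could epimerise towards the trans arrangement or undergo β-elimination. Prolonged hydrogenation could cleave the benzylic C2–O1 bond.
- Fallback: the ketone is reduced before the carboxyl is removed, and the carboxyl then leaves by a radical path.
- Setting out from 12, NaBH4 (MeOH–THF, −40 °C, hydride again from the face opposite the C2 and C3 groups) should give benzyl (3S,4R,5S)-4-{[(tert-butyldimethylsilyl)oxy]methyl}-5-(3,4-dimethoxyphenyl)-3-hydroxyoxolane-2-carboxylate F4.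
- Brief hydrogenolysis (H2, Pd/C, EtOAc) should give (3S,4R,5S)-4-{[(tert-butyldimethylsilyl)oxy]methyl}-5-(3,4-dimethoxyphenyl)-3-hydroxyoxolane-2-carboxylic acid F5.
- Coupling with 1-hydroxypyridine-2(1H)-thione (DCC, CH2Cl2, dark) should give the Barton ester 2-thioxopyridin-1(2H)-yl (3S,4R,5S)-4-{[(tert-butyldimethylsilyl)oxy]methyl}-5-(3,4-dimethoxyphenyl)-3-hydroxyoxolane-2-carboxylate F6.
- Photolysis with t-BuSH (Barton reductive decarboxylation) puts hydrogen on C5 and comes back to the route at 15, so 14 is never made.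

**Step 3.**
- Risk: carbene dimerisation or attack on the electron-rich arene could outpace insertion into the hindered, hydrogen-bonded carbinol.
- Fallback: the carbenoid is replaced by an SN2 alkylation under non-basic conditions.
- Benzyl glycolate is converted with Tf2O and 2,6-lutidine (CH2Cl2, −78 °C) into benzyl 2-{[(trifluoromethyl)sulfonyl]oxy}acetate F7.
- Setting out from 8, treatment with this triflate and 2,6-di-tert-butyl-4-methylpyridine (CH2Cl2, 0 °C → rt) should alkylate the carbinol oxygen without forming an alkoxide. This comes back to the route at 10.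

Further compounds
F1 | step 4 | (2S,3S)-2-{[(tert-butyldimethylsilyl)oxy]methyl}-3-(3,4-dimethoxyphenyl)-3-hydroxy-N-methoxy-N-methylpropanamide | CON(C)C(=O)[C@@H](CO[Si](C)(C)C(C)(C)C)[C@H](O)c1ccc(OC)c(OC)c1
F2 | step 4 | benzyl (4S,5S)-4-{[(tert-butyldimethylsilyl)oxy]methyl}-5-(3,4-dimethoxyphenyl)-5-hydroxy-3-oxopentanoate | O=C(CC(=O)[C@@H](CO[Si](C)(C)C(C)(C)C)[C@H](O)c1ccc(OC)c(OC)c1)OCc1ccccc1
F3 | step 4 | benzyl (4S,5S)-4-{[(tert-butyldimethylsilyl)oxy]methyl}-2-diazo-5-(3,4-dimethoxyphenyl)-5-hydroxy-3-oxopentanoate | O=C(C(=[N+]=[N-])C(=O)[C@@H](CO[Si](C)(C)C(C)(C)C)[C@H](O)c1ccc(OC)c(OC)c1)OCc1ccccc1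
F4 | step 5 | benzyl (3S,4R,5S)-4-{[(tert-butyldimethylsilyl)oxy]methyl}-5-(3,4-dimethoxyphenyl)-3-hydroxyoxolane-2-carboxylate | O=C(OCc1ccccc1)C1O[C@H](c2ccc(OC)c(OC)c2)[C@H](CO[Si](C)(C)C(C)(C)C)[C@@H]1O
F5 | step 5 | (3S,4R,5S)-4-{[(tert-butyldimethylsilyl)oxy]methyl}-5-(3,4-dimethoxyphenyl)-3-hydroxyoxolane-2-carboxylic acid | O=C(O)C1O[C@H](c2ccc(OC)c(OC)c2)[C@H](CO[Si](C)(C)C(C)(C)C)[C@@H]1O
F6 | step 5 | 2-thioxopyridin-1(2H)-yl (3S,4R,5S)-4-{[(tert-butyldimethylsilyl)oxy]methyl}-5-(3,4-dimethoxyphenyl)-3-hydroxyoxolane-2-carboxylate | O=C(On1ccccc1=S)C1O[C@H](c2ccc(OC)c(OC)c2)[C@H](CO[Si](C)(C)C(C)(C)C)[C@@H]1O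
F7 | step 3 | benzyl 2-{[(trifluoromethyl)sulfonyl]oxy}acetate | O=C(COS(=O)(=O)C(F)(F)F)OCc1ccccc1
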